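**Plan** (oxolane numbering O1, C2 = CO2H carbon, C3 = carbinol, C4, C5; chain C6–C24 outward from C5)
1. Cuts: C7–C8 (sp2–sp2, Stille) gives iodovinyl oxolane acid 16 and stannyl pentaenyl dione 30; in 30, C16=C17 and C20=C21 (two Wittig olefinations of a 2,3-dioxobutane bis-ylide) and C12=C13 (vinylogous HWE); in 16, the ring bond C4–C5.
2. Enabling feature: ring O1 lies between C2 (α to the C3 carbinol) and C5 (β to it), so O1–C5–C4–C3(O) is a β-alkoxy-carbonyl (aldol) retron; C2–C3 map onto an α-hydroxy acid, C5 onto an aldehyde carbon, C4 onto a methylene added to the carboxyl carbon.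
3. Forward: (R)-glyceric acid and (E)-3-iodoacrolein are tied as a 1,3-dioxolan-4-one (temporary ring), the lactone C=O is methylenated, and a Petasis–Ferrier rearrangement with in situ reduction closes the oxolane at C4–C5.
4. The C2 side chain is then raised to the acid; the polyene-dione arm is built separately and joined in the last step, with no deprotection after it.
5. Stereochemistry: the glycerate centre (C2) relays C5 and C3 in the key step (all-cis expected); C2 is then inverted by thermodynamic epimerisation of the aldehyde to the 2,3-trans/2,5-trans array; the sec-butyl centre comes from (R)-2-methylbutan-1-ol; all alkenes are E from stabilised ylides, syn-hydrostannation and stereoretentive coupling.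

Key step: step 6

Remark: the rearrangement is expected to give the 2,5-cis, 3-OH-cis oxolane, as is usual for this class of enol acetal; the route therefore plans from the outset to correct C2 in step 9.

Step 1
Reactants: 1 methyl (2R)-2,3-dihydroxypropanoate
Product: 2 methyl (2R)-3-{[tert-butyl(dimethyl)silyl]oxy}-2-hydroxypropanoate
Conditions: TBSCl (1.05 equiv), imidazole, CH2Cl2, −20 → 0 °C
Reagents that add atoms: tert-butyldimethylsilyl chloride, CC(C)(C)[Si](C)(C)Cl
Why: Silyl ether formation is selective for the primary hydroxyl, the secondary one being hindered and deactivated by the ester.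

Step 2
Reactants: 2 methyl (2R)-3-{[tert-butyl(dimethyl)silyl]oxy}-2-hydroxypropanoate
Product: 3 (2R)-3-{[tert-butyl(dimethyl)silyl]oxy}-2-hydroxypropanoic acid
Conditions: LiOH·H2O, THF–H2O, 0 °C; then 1 M HCl to pH 3–4, EtOAc
Reagents that add atoms: lithium hydroxide, [Li+].[OH-]
Why: Ester saponification at 0 °C should leave the α-stereocentre and the primary silyl ether intact.

Step 3
Reactants: 4 ethyl (2E)-3-iodoprop-2-enoate
Product: 5 (2E)-3-iodoprop-2-enal
Conditions: DIBAL-H (1.05 equiv), CH2Cl2, −78 °C; MeOH, aq. Rochelle salt; used at once as a cold CH2Cl2 solution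
Reagents that add atoms: none
Why: DIBAL half-reduction of an ester stops at the aldehyde because the tetrahedral aluminium hemiacetal is stable at −78 °C; the E alkene is untouched.

Step 4
Reactants: 3 (2R)-3-{[tert-butyl(dimethyl)silyl]oxy}-2-hydroxypropanoic acid; 5 (2E)-3-iodoprop-2-enal
Product: 7 (2R,5R)-5-({[tert-butyl(dimethyl)silyl]oxy}methyl)-2-[(E)-2-iodoethenyl]-1,3-dioxolan-4-one, via bis-TMS derivative 6 (not isolated)
Conditions: (i) HMDS, CH2Cl2, rt, concentrate; (ii) 5 (1.3 equiv), TMSOTf (0.1 equiv), CH2Cl2, −78 °C; pyridine quench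
Reagents that add atoms: none
Why: TMSOTf-catalysed condensation of a silyl ester/silyl ether with an aldehyde (1,3-dioxolan-4-one formation) runs at −78 °C and so tolerates the labile enal; the cis acetal is expected, but this centre is erased in step 6.

Step 5
Reactants: 7 (2R,5R)-5-({[tert-butyl(dimethyl)silyl]oxy}methyl)-2-[(E)-2-iodoethenyl]-1,3-dioxolan-4-one
Product: 8 (2R,4R)-4-({[tert-butyl(dimethyl)silyl]oxy}methyl)-2-[(E)-2-iodoethenyl]-5-methylidene-1,3-dioxolane
Conditions: Cp2TiMe2 (2.5 equiv), THF, 65 °C, dark; hexanes, filtration through basic alumina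
Reagents that add atoms: dimethyltitanocene, [CH3-].[CH3-].[Ti+4].c1cc[cH-]c1.c1cc[cH-]c1
Why: Petasis methylenation (titanium methylidene olefination of the lactone carbonyl) is non-basic, so the α-stereocentre, the acetal and the vinyl iodide should survive.

Step 6
Reactants: 8 (2R,4R)-4-({[tert-butyl(dimethyl)silyl]oxy}methyl)-2-[(E)-2-iodoethenyl]-5-methylidene-1,3-dioxolane
Product: 10 (2R,3R,5R)-2-({[tert-butyl(dimethyl)silyl]oxy}methyl)-5-[(E)-2-iodoethenyl]oxolan-3-ol, via oxolan-3-one 9 (not isolated)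
Conditions: i-Bu3Al (3 equiv), toluene, −78 → 0 °C; aq. Rochelle salt
Reagents that add atoms: none
Why: i-Bu3Al binds the enol-ether oxygen and ionises the acetal C–O bond to a contact ion pair of an (E)-oxocarbenium ion (O1=C5, stabilised by the iodovinyl group) and an aluminium enolate (C3=C4), which recombines through carbon to form C4–C5; this is the Petasis–Ferrier rearrangement, and the closest known reaction type is the same rearrangement–reduction of 2,5-disubstituted 4-methylene-1,3-dioxolanes from simple α-hydroxy acids. The oxolane closes in the 5-(enolendo)-endo-trig mode, formally disfavoured but enforced because both partners stay joined through C2–O1 (equivalently a 1,3 O→C shift of C5). C5 is set by the resident C2 centre: in the envelope transition state the CH2OTBS group and the oxocarbenium substituent should both lie pseudo-equatorial, giving the 2,5-cis ketone 9 whichever acetal epimer of 8 enters. C3 is set when a β-hydride of an isobutyl group on the carbonyl-bound aluminium is delivered to the face opposite the C2 and C5 substituents, which should give the all-cis alcohol. The step needs carbon recombination at C5 rather than at C7, secured because attack at C7 would place an E alkene in a seven-membered ring, and it needs a non-chelating silyl ether at C1 so that sterics alone decide both faces. C2 is deliberately left cis to its neighbours here and is inverted in step 9.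

Step 7
Reactants: 10 (2R,3R,5R)-2-({[tert-butyl(dimethyl)silyl]oxy}methyl)-5-[(E)-2-iodoethenyl]oxolan-3-ol
Product: 11 (2R,3R,5R)-3-{[tert-butyl(dimethyl)silyl]oxy}-2-({[tert-butyl(dimethyl)silyl]oxy}methyl)-5-[(E)-2-iodoethenyl]oxolane
Conditions: TBSOTf, 2,6-lutidine, CH2Cl2, −78 → 0 °C
Reagents that add atoms: tert-butyldimethylsilyl triflate, CC(C)(C)[Si](C)(C)OS(=O)(=O)C(F)(F)F
Why: Silylation with a silyl triflate protects the hindered secondary alcohol, blocking retro-aldol cleavage in step 9.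

Step 8
Reactants: 11 (2R,3R,5R)-3-{[tert-butyl(dimethyl)silyl]oxy}-2-({[tert-butyl(dimethyl)silyl]oxy}methyl)-5-[(E)-2-iodoethenyl]oxolane
Product: 12 [(2R,3R,5R)-3-{[tert-butyl(dimethyl)silyl]oxy}-5-[(E)-2-iodoethenyl]oxolan-2-yl]methanol
Conditions: HF·pyridine, pyridine, THF, 0 °C
Reagents that add atoms: none
Why: Buffered fluoride desilylation is selective for the primary silyl ether over the flanked secondary one on steric grounds.

Step 9
Reactants: 12 [(2R,3R,5R)-3-{[tert-butyl(dimethyl)silyl]oxy}-5-[(E)-2-iodoethenyl]oxolan-2-yl]methanol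
Product: 14 (2R,3R,5R)-3-{[tert-butyl(dimethyl)silyl]oxy}-5-[(E)-2-iodoethenyl]oxolane-2-carbaldehyde, via cis-aldehyde 13 (not isolated)
Conditions: (i) Dess–Martin periodinane, CH2Cl2, 0 °C → rt; aq. NaHCO3/Na2S2O3 work-up; (ii) K2CO3 (0.3 equiv), MeOH, 0 °C → rt
Reagents that add atoms: none
Why: Dess–Martin oxidation gives the all-cis aldehyde, and carbonate-mediated enolisation (thermodynamic epimerisation of an α-alkoxy aldehyde) should move the formyl group to the face opposite the C3 silyloxy and C5 iodovinyl groups, so the final C2 configuration is set under thermodynamic control.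

Step 10
Reactants: 14 (2R,3R,5R)-3-{[tert-butyl(dimethyl)silyl]oxy}-5-[(E)-2-iodoethenyl]oxolane-2-carbaldehyde
Product: 15 (2R,3R,5R)-3-{[tert-butyl(dimethyl)silyl]oxy}-5-[(E)-2-iodoethenyl]oxolane-2-carboxylic acid
Conditions: NaClO2, NaH2PO4, 2-methylbut-2-ene, t-BuOH–H2O, 0 °C → rt
Reagents that add atoms: sodium chlorite, [Na+].[O-]Cl=O
Why: Pinnick oxidation converts the aldehyde to the acid under buffered conditions that spare the vinyl iodide; C2 is already the stable epimer.

Step 11
Reactants: 15 (2R,3R,5R)-3-{[tert-butyl(dimethyl)silyl]oxy}-5-[(E)-2-iodoethenyl]oxolane-2-carboxylic acid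
Product: 16 (2R,3R,5R)-3-hydroxy-5-[(E)-2-iodoethenyl]oxolane-2-carboxylic acid
Conditions: aq. HF (48%), MeCN, 0 °C → rt
Reagents that add atoms: none
Why: Fluoride-mediated desilylation frees the C3 hydroxyl before the polyene is present, so the sensitive hexaene-dione never meets a deprotection.

Step 12
Reactants: 17 (2E)-pent-2-en-4-yn-1-ol
Product: 18 (2E,4E)-5-(tributylstannyl)penta-2,4-dien-1-ol
Conditions: Bu3SnH, PdCl2(PPh3)2 (2 mol %), THF, 0 °C
Reagents that add atoms: tributyltin hydride, CCCC[SnH](CCCC)CCCC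
Why: Pd-catalysed hydrostannation adds Sn–H syn across the terminal alkyne with tin at the terminus, giving the E vinylstannane.

Step 13
Reactants: 18 (2E,4E)-5-(tributylstannyl)penta-2,4-dien-1-ol
Product: 19 (2E,4E)-5-(tributylstannyl)penta-2,4-dienal
Conditions: MnO2, CH2Cl2, rt, dark
Reagents that add atoms: none
Why: MnO2 oxidises the allylic alcohol selectively and leaves the C–Sn bond alone.

Step 14
Reactants: 19 (2E,4E)-5-(tributylstannyl)penta-2,4-dienal; 20 ethyl (2E)-4-(diethoxyphosphoryl)but-2-enoate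
Product: 21 ethyl (2E,4E,6E,8E)-9-(tributylstannyl)nona-2,4,6,8-tetraenoate
Conditions: 20, LiHMDS, THF, −78 °C; then 19, −78 → 0 °C
Reagents that add atoms: none
Why: The vinylogous Horner–Wadsworth–Emmons olefination adds four carbons and should form the new alkene E.

Step 15
Reactants: 21 ethyl (2E,4E,6E,8E)-9-(tributylstannyl)nona-2,4,6,8-tetraenoate
Product: 22 (2E,4E,6E,8E)-9-(tributylstannyl)nona-2,4,6,8-tetraen-1-ol
Conditions: DIBAL-H (2.2 equiv), CH2Cl2, −78 °C; aq. Rochelle salt
Reagents that add atoms: none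
Why: DIBAL reduces the conjugated ester 1,2 to the allylic alcohol without touching the stannane.

Step 16
Reactants: 22 (2E,4E,6E,8E)-9-(tributylstannyl)nona-2,4,6,8-tetraen-1-ol
Product: 23 (2E,4E,6E,8E)-9-(tributylstannyl)nona-2,4,6,8-tetraenal
Conditions: MnO2, CH2Cl2, rt, dark
Reagents that add atoms: none
Why: MnO2 oxidation of the polyenylic alcohol is mild enough for the stannyl tetraene.

Step 17
Reactants: 24 1,4-dibromobutane-2,3-dione
Product: 26 1,4-bis(triphenyl-λ5-phosphanylidene)butane-2,3-dione, via bis-phosphonium dibromide 25 (not isolated)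
Conditions: (i) PPh3 (2.1 equiv), THF, rt; (ii) aq. Na2CO3, CH2Cl2, 0 °C
Reagents that add atoms: triphenylphosphine, c1ccc(cc1)P(c1ccccc1)c1ccccc1
Why: SN2 alkylation of PPh3 by both α-bromoketone termini, then deprotonation, gives the doubly keto-stabilised bis-ylide that carries the 1,2-dione.

Step 18
Reactants: 27 (2R)-2-methylbutan-1-ol; 26 1,4-bis(triphenyl-λ5-phosphanylidene)butane-2,3-dione
Product: 29 (4E,6R)-6-methyl-1-(triphenyl-λ5-phosphanylidene)oct-4-ene-2,3-dione, via (R)-2-methylbutanal 28 (not isolated)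
Conditions: (i) 27, Dess–Martin periodinane, CH2Cl2, 0 °C → rt; aq. NaHCO3/Na2S2O3 wash, dry; (ii) the solution added slowly to 26 (3 equiv), CH2Cl2, rt
Reagents that add atoms: none
Why: Wittig olefination with a stabilised ylide is E-selective and base-free, so the α-stereocentre of the volatile aldehyde should be kept, and the excess of bis-ylide favours mono-olefination.

Step 19
Reactants: 29 (4E,6R)-6-methyl-1-(triphenyl-λ5-phosphanylidene)oct-4-ene-2,3-dione; 23 (2E,4E,6E,8E)-9-(tributylstannyl)nona-2,4,6,8-tetraenal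
Product: 30 (3R,4E,8E,10E,12E,14E,16E)-3-methyl-17-(tributylstannyl)heptadeca-4,8,10,12,14,16-hexaene-6,7-dione
Conditions: toluene, 60 °C, dark, BHT (trace)
Reagents that add atoms: none
Why: A second Wittig olefination of the remaining stabilised ylide with the polyenal should give the C16=C17 alkene E under neutral conditions that the 1,2-dione and the stannane tolerate.

Step 20
Reactants: 16 (2R,3R,5R)-3-hydroxy-5-[(E)-2-iodoethenyl]oxolane-2-carboxylic acid; 30 (3R,4E,8E,10E,12E,14E,16E)-3-methyl-17-(tributylstannyl)heptadeca-4,8,10,12,14,16-hexaene-6,7-dione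
Product: 31 (2R,3R,5R)-3-hydroxy-5-[(1E,3E,5E,7E,9E,11E,15E,17R)-17-methyl-13,14-dioxononadeca-1,3,5,7,9,11,15-heptaen-1-yl]oxolane-2-carboxylic acid
Conditions: Pd2(dba)3·CHCl3 (5 mol %), AsPh3 (20 mol %), DMF–THF, rt, dark, degassed; 30 in slight excess
Reagents that add atoms: none
Why: Stille cross-coupling of a vinyl iodide with a vinylstannane joins C7–C8 at room temperature with retention of both alkene geometries and tolerates the free hydroxyl, carboxylic acid and dione.

**Compound list**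
1 | methyl (2R)-2,3-dihydroxypropanoate | COC(=O)[C@H](O)CO | starting material
2 | methyl (2R)-3-{[tert-butyl(dimethyl)silyl]oxy}-2-hydroxypropanoate | COC(=O)[C@H](O)CO[Si](C)(C)C(C)(C)C | intermediate
3 | (2R)-3-{[tert-butyl(dimethyl)silyl]oxy}-2-hydroxypropanoic acid | OC(=O)[C@H](O)CO[Si](C)(C)C(C)(C)C | intermediate
4 | ethyl (2E)-3-iodoprop-2-enoate | CCOC(=O)/C=C/I | starting material
5 | (2E)-3-iodoprop-2-enal | O=C/C=C/I | intermediate
6 | trimethylsilyl (2R)-3-{[tert-butyl(dimethyl)silyl]oxy}-2-[(trimethylsilyl)oxy]propanoate | C[Si](C)(C)OC(=O)[C@H](O[Si](C)(C)C)CO[Si](C)(C)C(C)(C)C | intermediate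
7 | (2R,5R)-5-({[tert-butyl(dimethyl)silyl]oxy}methyl)-2-[(E)-2-iodoethenyl]-1,3-dioxolan-4-one (cis acetal) | O=C1O[C@H](/C=C/I)O[C@@H]1CO[Si](C)(C)C(C)(C)C | intermediate
8 | (2R,4R)-4-({[tert-butyl(dimethyl)silyl]oxy}methyl)-2-[(E)-2-iodoethenyl]-5-methylidene-1,3-dioxolane | C=C1O[C@H](/C=C/I)O[C@@H]1CO[Si](C)(C)C(C)(C)C | intermediate
9 | (2R,5R)-2-({[tert-butyl(dimethyl)silyl]oxy}methyl)-5-[(E)-2-iodoethenyl]oxolan-3-one | I/C=C/[C@H]1CC(=O)[C@@H](CO[Si](C)(C)C(C)(C)C)O1 | intermediate
10 | (2R,3R,5R)-2-({[tert-butyl(dimethyl)silyl]oxy}methyl)-5-[(E)-2-iodoethenyl]oxolan-3-ol | I/C=C/[C@H]1C[C@@H](O)[C@@H](CO[Si](C)(C)C(C)(C)C)O1 | intermediate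
11 | (2R,3R,5R)-3-{[tert-butyl(dimethyl)silyl]oxy}-2-({[tert-butyl(dimethyl)silyl]oxy}methyl)-5-[(E)-2-iodoethenyl]oxolane | I/C=C/[C@H]1C[C@@H](O[Si](C)(C)C(C)(C)C)[C@@H](CO[Si](C)(C)C(C)(C)C)O1 | intermediate
12 | [(2R,3R,5R)-3-{[tert-butyl(dimethyl)silyl]oxy}-5-[(E)-2-iodoethenyl]oxolan-2-yl]methanol | I/C=C/[C@H]1C[C@@H](O[Si](C)(C)C(C)(C)C)[C@@H](CO)O1 | intermediate
13 | (2S,3R,5R)-3-{[tert-butyl(dimethyl)silyl]oxy}-5-[(E)-2-iodoethenyl]oxolane-2-carbaldehyde | I/C=C/[C@H]1C[C@@H](O[Si](C)(C)C(C)(C)C)[C@@H](C=O)O1 | intermediate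
14 | (2R,3R,5R)-3-{[tert-butyl(dimethyl)silyl]oxy}-5-[(E)-2-iodoethenyl]oxolane-2-carbaldehyde | I/C=C/[C@H]1C[C@@H](O[Si](C)(C)C(C)(C)C)[C@H](C=O)O1 | intermediate
15 | (2R,3R,5R)-3-{[tert-butyl(dimethyl)silyl]oxy}-5-[(E)-2-iodoethenyl]oxolane-2-carboxylic acid | I/C=C/[C@H]1C[C@@H](O[Si](C)(C)C(C)(C)C)[C@H](C(=O)O)O1 | intermediate
16 | (2R,3R,5R)-3-hydroxy-5-[(E)-2-iodoethenyl]oxolane-2-carboxylic acid | I/C=C/[C@H]1C[C@@H](O)[C@H](C(=O)O)O1 | intermediate
17 | (2E)-pent-2-en-4-yn-1-ol | OC/C=C/C#C | starting material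
18 | (2E,4E)-5-(tributylstannyl)penta-2,4-dien-1-ol | OC/C=C/C=C/[Sn](CCCC)(CCCC)CCCC | intermediate
19 | (2E,4E)-5-(tributylstannyl)penta-2,4-dienal | O=C/C=C/C=C/[Sn](CCCC)(CCCC)CCCC | intermediate
20 | ethyl (2E)-4-(diethoxyphosphoryl)but-2-enoate | CCOC(=O)/C=C/CP(=O)(OCC)OCC | starting material
21 | ethyl (2E,4E,6E,8E)-9-(tributylstannyl)nona-2,4,6,8-tetraenoate | CCOC(=O)/C=C/C=C/C=C/C=C/[Sn](CCCC)(CCCC)CCCC | intermediate
22 | (2E,4E,6E,8E)-9-(tributylstannyl)nona-2,4,6,8-tetraen-1-ol | OC/C=C/C=C/C=C/C=C/[Sn](CCCC)(CCCC)CCCC | intermediate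
23 | (2E,4E,6E,8E)-9-(tributylstannyl)nona-2,4,6,8-tetraenal | O=C/C=C/C=C/C=C/C=C/[Sn](CCCC)(CCCC)CCCC | intermediate
24 | 1,4-dibromobutane-2,3-dione | BrCC(=O)C(=O)CBr | starting material
25 | (2,3-dioxobutane-1,4-diyl)bis(triphenylphosphonium) dibromide | [Br-].[Br-].O=C(C[P+](c1ccccc1)(c1ccccc1)c1ccccc1)C(=O)C[P+](c1ccccc1)(c1ccccc1)c1ccccc1 | intermediate
26 | 1,4-bis(triphenyl-λ5-phosphanylidene)butane-2,3-dione | O=C(C=P(c1ccccc1)(c1ccccc1)c1ccccc1)C(=O)C=P(c1ccccc1)(c1ccccc1)c1ccccc1 | intermediate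
27 | (2R)-2-methylbutan-1-ol | CC[C@@H](C)CO | starting material
28 | (2R)-2-methylbutanal | CC[C@@H](C)C=O | intermediate
29 | (4E,6R)-6-methyl-1-(triphenyl-λ5-phosphanylidene)oct-4-ene-2,3-dione | CC[C@@H](C)/C=C/C(=O)C(=O)C=P(c1ccccc1)(c1ccccc1)c1ccccc1 | intermediate
30 | (3R,4E,8E,10E,12E,14E,16E)-3-methyl-17-(tributylstannyl)heptadeca-4,8,10,12,14,16-hexaene-6,7-dione | CC[C@@H](C)/C=C/C(=O)C(=O)/C=C/C=C/C=C/C=C/C=C/[Sn](CCCC)(CCCC)CCCC | intermediate
31 | (2R,3R,5R)-3-hydroxy-5-[(1E,3E,5E,7E,9E,11E,15E,17R)-17-methyl-13,14-dioxononadeca-1,3,5,7,9,11,15-heptaen-1-yl]oxolane-2-carboxylic acid | CC[C@@H](C)/C=C/C(=O)C(=O)/C=C/C=C/C=C/C=C/C=C/C=C/[C@H]1C[C@@H](O)[C@H](C(=O)O)O1 | target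

**Totals**
Total step count: 20. Longest linear sequence: 11 steps (1, 2, 4–11, 20).

**Steps most likely to fail**

Step 6. The ion-pair recombination may lose facial control at C5, or the oxocarbenium ion may be reduced by the aluminium reagent before the C–C bond forms. The fallback sets out from 2 and comes back at 10. It starts with O-alkylation of 2 with (E)-3-bromo-1-iodoprop-1-ene (Ag2O, CH2Cl2), which gives methyl (2R)-3-{[tert-butyl(dimethyl)silyl]oxy}-2-{[(2E)-3-iodoprop-2-en-1-yl]oxy}propanoate F1. Saponification (LiOH) gives (2R)-3-{[tert-butyl(dimethyl)silyl]oxy}-2-{[(2E)-3-iodoprop-2-en-1-yl]oxy}propanoic acid F2. The mixed anhydride (i-BuOCOCl, N-methylmorpholine) and diazomethane give (3R)-4-{[tert-butyl(dimethyl)silyl]oxy}-1-diazo-3-{[(2E)-3-iodoprop-2-en-1-yl]oxy}butan-2-one F3. Rh2(OAc)4-catalysed 1,5 C–H insertion of the carbenoid into the allylic ether C–H forms the same C4–C5 bond and is expected to favour the 2,5-cis ketone 9, here isolated. L-Selectride reduction from the face opposite the C2 substituent returns to 10.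

Step 9. β-Elimination of silanolate from the aldehyde enolate may compete with epimerisation, or equilibration may stop short. The fallback sets out from 10 and comes back at 16, so that it also replaces steps 7, 8, 10 and 11. Dess–Martin oxidation of 10 gives ketone 9, here isolated. DBU in CH2Cl2 equilibrates C2 through the enol; the 2,5-trans isomer (2S,5R)-2-({[tert-butyl(dimethyl)silyl]oxy}methyl)-5-[(E)-2-iodoethenyl]oxolan-3-one F4 is separated and the cis isomer is recycled. HF·pyridine frees (2S,5R)-2-(hydroxymethyl)-5-[(E)-2-iodoethenyl]oxolan-3-one F5. Hydroxyl-directed reduction with Me4NBH(OAc)3 (MeCN–AcOH, −20 °C) delivers hydride from the face of the CH2OH arm and should give (2S,3R,5R)-2-(hydroxymethyl)-5-[(E)-2-iodoethenyl]oxolan-3-ol F6. TEMPO/PhI(OAc)2 in MeCN–water oxidises only the primary alcohol to the acid, which rejoins the route at 16.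

Step 19. The doubly carbonyl-stabilised ylide may olefinate the deactivated tetraenal too slowly, so that the stannyl polyene decays on prolonged heating. The fallback sets out from 29 and comes back at 30. Wittig reaction of 29 with the small, reactive aldehyde 5 (CH2Cl2, rt) gives (1E,3E,7E,9R)-1-iodo-9-methylundeca-1,3,7-triene-5,6-dione F7. Stille coupling of this iodide with an excess of (1E,3E,5E)-1,6-bis(tributylstannyl)hexa-1,3,5-triene, under the conditions of step 20, gives 30.

**Further compounds**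
F1 | step 6 | methyl (2R)-3-{[tert-butyl(dimethyl)silyl]oxy}-2-{[(2E)-3-iodoprop-2-en-1-yl]oxy}propanoate | COC(=O)[C@H](OC/C=C/I)CO[Si](C)(C)C(C)(C)C
F2 | step 6 | (2R)-3-{[tert-butyl(dimethyl)silyl]oxy}-2-{[(2E)-3-iodoprop-2-en-1-yl]oxy}propanoic acid | OC(=O)[C@H](OC/C=C/I)CO[Si](C)(C)C(C)(C)C
F3 | step 6 | (3R)-4-{[tert-butyl(dimethyl)silyl]oxy}-1-diazo-3-{[(2E)-3-iodoprop-2-en-1-yl]oxy}butan-2-one | [N-]=[N+]=CC(=O)[C@H](OC/C=C/I)CO[Si](C)(C)C(C)(C)C
F4 | step 9 | (2S,5R)-2-({[tert-butyl(dimethyl)silyl]oxy}methyl)-5-[(E)-2-iodoethenyl]oxolan-3-one | I/C=C/[C@H]1CC(=O)[C@H](CO[Si](C)(C)C(C)(C)C)O1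
F5 | step 9 | (2S,5R)-2-(hydroxymethyl)-5-[(E)-2-iodoethenyl]oxolan-3-one | I/C=C/[C@H]1CC(=O)[C@H](CO)O1
F6 | step 9 | (2S,3R,5R)-2-(hydroxymethyl)-5-[(E)-2-iodoethenyl]oxolan-3-ol | I/C=C/[C@H]1C[C@@H](O)[C@H](CO)O1
F7 | step 19 | (1E,3E,7E,9R)-1-iodo-9-methylundeca-1,3,7-triene-5,6-dione | CC[C@@H](C)/C=C/C(=O)C(=O)/C=C/C=C/I
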